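**Plan**

1. Retrosynthetic cuts, in order: the side chain (C1' carbinol from an α-hydroxy ketone, and C5–C1' from a C5 aryllithium plus an (R)-lactic Weinreb amide); then C3–CH3 from C3–CO2Et, a helper that makes the carbene a donor/acceptor one; then the ring bond C2–C3 by carbene C–H insertion; last O1–C2 (Williamson) and C3a–C3 (Pd coupling of an aryl iodide with ethyl diazoacetate).
2. Enabling feature: C2 is a CH bonded to the ring oxygen O1 and to the 3,4-dimethoxyphenyl ring. Opened at C2–C3, it is the CH2 of an aryl benzyl ether whose hydridic C–H bonds lie 1,5 to a carbene at C3 on the neighbouring ring carbon C3a.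
3. Forward: both benzene rings are bought. O1–C2 joins them (step 2), the diazo carbon is placed on C3a (step 3), and the dihydrofuran ring, the only ring made, closes in step 4. The ester is then turned into the methyl group (steps 5–8) and the side chain is attached at C5 (steps 11–13) with fragment 14 (steps 9–10).
4. Stereochemistry: C2 from the chiral dirhodium carboxylate (choice between two enantiotopic hydrogens); C3 by epimerization to trans relative to C2; C2' from methyl (R)-lactate; C1' by Cram-chelate hydride delivery.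

Key step: step 4

Assumption: the sense of induction of the dirhodium catalyst is taken by analogy with closely related benzyl ether insertions (S ligand expected to give 2R), so the R ligand is specified for 2S; the bromine atom allows the assignment to be checked by anomalous-dispersion X-ray analysis at compound 8 or 11.

**Route**

Step 1
Reactants: 1 4-bromo-2-methoxyphenol
Product: 2 4-bromo-2-iodo-6-methoxyphenol
Conditions: NIS (1.05 equiv), TsOH·H2O (10 mol%), MeCN, 0 °C to rt
Reagents that add atoms: N-iodosuccinimide, O=C1CCC(=O)N1I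
Why: Electrophilic aromatic iodination in which the phenol hydroxyl directs, its para position is blocked by bromine, and iodine should therefore enter the free ortho position.

Step 2
Reactants: 2 4-bromo-2-iodo-6-methoxyphenol; 3 4-(bromomethyl)-1,2-dimethoxybenzene
Product: 4 5-bromo-2-[(3,4-dimethoxyphenyl)methoxy]-1-iodo-3-methoxybenzene
Conditions: K2CO3, DMF, rt
Reagents that add atoms: none
Why: Williamson ether synthesis (SN2 of the phenoxide on a reactive benzylic bromide) forms the O1–C2 bond and brings in C2 with its two enantiotopic hydrogens.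

Step 3
Reactants: 4 5-bromo-2-[(3,4-dimethoxyphenyl)methoxy]-1-iodo-3-methoxybenzene; 5 ethyl diazoacetate
Product: 6 ethyl 2-{5-bromo-2-[(3,4-dimethoxyphenyl)methoxy]-3-methoxyphenyl}-2-diazoacetate
Conditions: Pd(PPh3)4 (5 mol%), Ag2CO3 (0.5 equiv), Et3N, toluene, rt
Reagents that add atoms: none
Why: Palladium-catalysed cross-coupling of an aryl iodide with an acceptor diazo compound with retention of the diazo group (oxidative addition of zerovalent palladium into C–I, much faster than into C–Br at room temperature, then silver-assisted palladation of the diazo carbon and reductive elimination) gives the aryldiazoacetate in one operation.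

Step 4
Reactants: 6 ethyl 2-{5-bromo-2-[(3,4-dimethoxyphenyl)methoxy]-3-methoxyphenyl}-2-diazoacetate
Product: 7 ethyl (2S,3R)-5-bromo-2-(3,4-dimethoxyphenyl)-7-methoxy-2,3-dihydro-1-benzofuran-3-carboxylate (cis)
Conditions: Rh2(R-PTTL)4 (dirhodium tetrakis[N-phthaloyl-(R)-tert-leucinate], 1 mol%), toluene, −60 °C
Reagents that add atoms: none
Why: Loss of N2 at the dirhodium tetracarboxylate gives an electrophilic donor/acceptor rhodium carbene at C3, which inserts into one C2–H bond of the OCH2Ar group through a concerted, asynchronous three-centre (hydride-transfer-like) transition state; that bond is hydridic because C2 carries O1 and the electron-rich 3,4-dimethoxyphenyl ring. The closest known reaction type is the enantioselective intramolecular 1,5-C–H insertion of aryldiazoacetates into benzylic ether C–H bonds under chiral dirhodium carboxylate catalysis, which gives cis-2-aryl-2,3-dihydrobenzofuran-3-carboxylates. The ring O1–C2–C3–C3a–C7a closes by 1,5-insertion, that is by forming the C2–C3 bond through a five-membered transition-state ring. C2 is controlled by the catalyst, whose N-phthaloyl-tert-leucinate ligands should let only one of the two enantiotopic C2–H bonds reach the carbene (2S expected with the R ligand); C3 is set cis to the aryl group by the kinetic preference of the insertion transition state, a temporary configuration that step 5 corrects. The step needs chemoselectivity for this C–H bond over carbene dimerization, azine formation, oxonium ylide formation and addition to the dimethoxyphenyl ring; the 1,5 distance, the hydridic C2–H bond, the impossibility of a small-ring ylide from O1 and the low temperature should secure it, and the aryl bromide and methyl ethers are inert.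

Step 5
Reactants: 7 ethyl (2S,3R)-5-bromo-2-(3,4-dimethoxyphenyl)-7-methoxy-2,3-dihydro-1-benzofuran-3-carboxylate
Product: 8 ethyl (2S,3S)-5-bromo-2-(3,4-dimethoxyphenyl)-7-methoxy-2,3-dihydro-1-benzofuran-3-carboxylate (trans)
Conditions: NaOEt (0.3 equiv), EtOH–THF, 0 °C to rt
Reagents that add atoms: none
Why: Base-mediated epimerization through the ester enolate at C3 should move the ester to the face trans to the C2 aryl group (thermodynamic control), while C2, which has no acidifying group, keeps its configuration.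

Step 6
Reactants: 8 ethyl (2S,3S)-5-bromo-2-(3,4-dimethoxyphenyl)-7-methoxy-2,3-dihydro-1-benzofuran-3-carboxylate
Product: 9 [(2S,3R)-5-bromo-2-(3,4-dimethoxyphenyl)-7-methoxy-2,3-dihydro-1-benzofuran-3-yl]methanol
Conditions: LiAlH4, THF, 0 °C
Reagents that add atoms: none
Why: Hydride reduction of the ester to the primary alcohol touches no stereocentre (the descriptor at C3 changes only by priority), and the aryl bromide should be inert at 0 °C.

Step 7
Reactants: 9 [(2S,3R)-5-bromo-2-(3,4-dimethoxyphenyl)-7-methoxy-2,3-dihydro-1-benzofuran-3-yl]methanol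
Product: 10 [(2S,3R)-5-bromo-2-(3,4-dimethoxyphenyl)-7-methoxy-2,3-dihydro-1-benzofuran-3-yl]methyl 4-methylbenzenesulfonate
Conditions: TsCl, Et3N, DMAP (cat.), CH2Cl2, 0 °C to rt
Reagents that add atoms: 4-methylbenzenesulfonyl chloride, Cc1ccc(cc1)S(=O)(=O)Cl
Why: Sulfonylation of the unhindered primary alcohol activates the helper carbon for removal of its oxygen.

Step 8
Reactants: 10 [(2S,3R)-5-bromo-2-(3,4-dimethoxyphenyl)-7-methoxy-2,3-dihydro-1-benzofuran-3-yl]methyl 4-methylbenzenesulfonate
Product: 11 (2S,3S)-5-bromo-2-(3,4-dimethoxyphenyl)-7-methoxy-3-methyl-2,3-dihydro-1-benzofuran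
Conditions: LiBHEt3, THF, 0 °C to rt
Reagents that add atoms: none
Why: SN2 displacement of the primary tosylate by the strongly nucleophilic triethylborohydride (substitution favoured over E2) turns the former ester carbon into the C3 methyl group without involving C3.

Step 9
Reactants: 12 methyl (R)-lactate
Product: 13 methyl (2R)-2-[(tert-butyldimethylsilyl)oxy]propanoate
Conditions: TBSCl, imidazole, DMF, rt
Reagents that add atoms: tert-butyldimethylsilyl chloride, CC(C)(C)[Si](C)(C)Cl
Why: Imidazole-promoted silylation protects the secondary hydroxyl of the chiral-pool building block that supplies C2'.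

Step 10
Reactants: 13 methyl (2R)-2-[(tert-butyldimethylsilyl)oxy]propanoate
Product: 14 (2R)-2-[(tert-butyldimethylsilyl)oxy]-N-methoxy-N-methylpropanamide
Conditions: MeNHOMe·HCl, i-PrMgCl, THF, −20 to 0 °C
Reagents that add atoms: N,O-dimethylhydroxylamine hydrochloride, CNOC.Cl
Why: Aminolysis of the ester by the magnesium amide of N,O-dimethylhydroxylamine gives the Weinreb amide, a transformation that α-silyloxy esters undergo at low temperature without loss of configuration.

Step 11
Reactants: 11 (2S,3S)-5-bromo-2-(3,4-dimethoxyphenyl)-7-methoxy-3-methyl-2,3-dihydro-1-benzofuran; 14 (2R)-2-[(tert-butyldimethylsilyl)oxy]-N-methoxy-N-methylpropanamide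
Product: 16 (2R)-2-[(tert-butyldimethylsilyl)oxy]-1-[(2S,3S)-2-(3,4-dimethoxyphenyl)-7-methoxy-3-methyl-2,3-dihydro-1-benzofuran-5-yl]propan-1-one, via aryllithium 15 (not isolated)
Conditions: n-BuLi, THF, −78 °C; then 14, −78 to −40 °C; aq. NH4Cl
Reagents that add atoms: none
Why: Bromine–lithium exchange followed by Weinreb ketone synthesis, in which the chelated tetrahedral intermediate prevents over-addition and the lactate-derived stereocentre is carried over unchanged.

Step 12
Reactants: 16 (2R)-2-[(tert-butyldimethylsilyl)oxy]-1-[(2S,3S)-2-(3,4-dimethoxyphenyl)-7-methoxy-3-methyl-2,3-dihydro-1-benzofuran-5-yl]propan-1-one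
Product: 17 (2R)-1-[(2S,3S)-2-(3,4-dimethoxyphenyl)-7-methoxy-3-methyl-2,3-dihydro-1-benzofuran-5-yl]-2-hydroxypropan-1-one
Conditions: TBAF, AcOH, THF, 0 °C
Reagents that add atoms: none
Why: Fluoride-mediated desilylation, buffered with acetic acid so that the enolizable α-ketol should not epimerize, frees the hydroxyl needed for chelation.

Step 13
Reactants: 17 (2R)-1-[(2S,3S)-2-(3,4-dimethoxyphenyl)-7-methoxy-3-methyl-2,3-dihydro-1-benzofuran-5-yl]-2-hydroxypropan-1-one
Product: 18 (1S,2R)-1-[(2S,3S)-2-(3,4-dimethoxyphenyl)-7-methoxy-3-methyl-2,3-dihydro-1-benzofuran-5-yl]propane-1,2-diol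
Conditions: Zn(BH4)2, Et2O, −20 to 0 °C
Reagents that add atoms: none
Why: Chelation-controlled (Cram chelate) reduction, in which zinc ties the ketone oxygen and the α-hydroxyl into a five-membered chelate and hydride attacks the carbonyl face opposite the C2' methyl group, should give the anti (erythro) 1S,2R diol.

**Compound list**

1 | 4-bromo-2-methoxyphenol | COc1cc(Br)ccc1O | starting material
2 | 4-bromo-2-iodo-6-methoxyphenol | COc1cc(Br)cc(I)c1O | intermediate
3 | 4-(bromomethyl)-1,2-dimethoxybenzene (3,4-dimethoxybenzyl bromide) | COc1ccc(CBr)cc1OC | starting material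
4 | 5-bromo-2-[(3,4-dimethoxyphenyl)methoxy]-1-iodo-3-methoxybenzene | COc1ccc(COc2c(I)cc(Br)cc2OC)cc1OC | intermediate
5 | ethyl diazoacetate | CCOC(=O)C=[N+]=[N-] | starting material
6 | ethyl 2-{5-bromo-2-[(3,4-dimethoxyphenyl)methoxy]-3-methoxyphenyl}-2-diazoacetate | CCOC(=O)C(=[N+]=[N-])c1cc(Br)cc(OC)c1OCc1ccc(OC)c(OC)c1 | intermediate
7 | ethyl (2S,3R)-5-bromo-2-(3,4-dimethoxyphenyl)-7-methoxy-2,3-dihydro-1-benzofuran-3-carboxylate (cis) | COc1ccc([C@H]2Oc3c(OC)cc(Br)cc3[C@H]2C(=O)OCC)cc1OC | intermediate
8 | ethyl (2S,3S)-5-bromo-2-(3,4-dimethoxyphenyl)-7-methoxy-2,3-dihydro-1-benzofuran-3-carboxylate (trans) | COc1ccc([C@H]2Oc3c(OC)cc(Br)cc3[C@@H]2C(=O)OCC)cc1OC | intermediate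
9 | [(2S,3R)-5-bromo-2-(3,4-dimethoxyphenyl)-7-methoxy-2,3-dihydro-1-benzofuran-3-yl]methanol | COc1ccc([C@H]2Oc3c(OC)cc(Br)cc3[C@@H]2CO)cc1OC | intermediate
10 | [(2S,3R)-5-bromo-2-(3,4-dimethoxyphenyl)-7-methoxy-2,3-dihydro-1-benzofuran-3-yl]methyl 4-methylbenzenesulfonate | COc1ccc([C@H]2Oc3c(OC)cc(Br)cc3[C@@H]2COS(=O)(=O)c4ccc(C)cc4)cc1OC | intermediate
11 | (2S,3S)-5-bromo-2-(3,4-dimethoxyphenyl)-7-methoxy-3-methyl-2,3-dihydro-1-benzofuran | COc1ccc([C@H]2Oc3c(OC)cc(Br)cc3[C@@H]2C)cc1OC | intermediate
12 | methyl (R)-lactate | C[C@@H](O)C(=O)OC | starting material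
13 | methyl (2R)-2-[(tert-butyldimethylsilyl)oxy]propanoate | C[C@@H](O[Si](C)(C)C(C)(C)C)C(=O)OC | intermediate
14 | (2R)-2-[(tert-butyldimethylsilyl)oxy]-N-methoxy-N-methylpropanamide | C[C@@H](O[Si](C)(C)C(C)(C)C)C(=O)N(C)OC | intermediate
15 | [(2S,3S)-2-(3,4-dimethoxyphenyl)-7-methoxy-3-methyl-2,3-dihydro-1-benzofuran-5-yl]lithium (aryllithium, not isolated) | COc1ccc([C@H]2Oc3c(OC)cc([Li])cc3[C@@H]2C)cc1OC | intermediate
16 | (2R)-2-[(tert-butyldimethylsilyl)oxy]-1-[(2S,3S)-2-(3,4-dimethoxyphenyl)-7-methoxy-3-methyl-2,3-dihydro-1-benzofuran-5-yl]propan-1-one | COc1ccc([C@H]2Oc3c(OC)cc(C(=O)[C@@H](C)O[Si](C)(C)C(C)(C)C)cc3[C@@H]2C)cc1OC | intermediate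
17 | (2R)-1-[(2S,3S)-2-(3,4-dimethoxyphenyl)-7-methoxy-3-methyl-2,3-dihydro-1-benzofuran-5-yl]-2-hydroxypropan-1-one | COc1ccc([C@H]2Oc3c(OC)cc(C(=O)[C@@H](C)O)cc3[C@@H]2C)cc1OC | intermediate
18 | (1S,2R)-1-[(2S,3S)-2-(3,4-dimethoxyphenyl)-7-methoxy-3-methyl-2,3-dihydro-1-benzofuran-5-yl]propane-1,2-diol | COc1ccc([C@H]2Oc3c(OC)cc([C@H](O)[C@@H](C)O)cc3[C@@H]2C)cc1OC | target

**Step count**

Total steps: 13. Longest linear sequence: 11 (steps 1–8 and 11–13, from 1); the side-chain fragment 14 takes 2 steps (9–10).

**Steps most likely to fail, with fallbacks**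

Step 4. The discrimination between the two enantiotopic C2–H bonds may be incomplete, because the flanking methoxy group twists the benzyloxy arm out of the arene plane. The carbene may also be diverted into dimerization, azine formation or attack on the dimethoxyphenyl ring. A moderate enantiomeric excess could still be raised by recrystallization of 8 or 9, and any residual minor enantiomer becomes a diastereomer at 16.

The fallback moves stereocontrol to a substrate-bound auxiliary used with a matched catalyst, which should give the trans ester directly. It sets out from 4 and returns at 9, so steps 5 and 6 are bypassed. Ethyl (S)-lactate and pyrrolidine (neat, rt) give (S)-2-hydroxy-1-(pyrrolidin-1-yl)propan-1-one F1. Bromoacetyl bromide and pyridine in CH2Cl2 convert it into (S)-1-oxo-1-(pyrrolidin-1-yl)propan-2-yl 2-bromoacetate F2. N,N'-Ditosylhydrazine and DBU in THF then give (S)-1-oxo-1-(pyrrolidin-1-yl)propan-2-yl 2-diazoacetate F3. Coupling of F3 with 4 under the conditions of step 3 gives (S)-1-oxo-1-(pyrrolidin-1-yl)propan-2-yl 2-{5-bromo-2-[(3,4-dimethoxyphenyl)methoxy]-3-methoxyphenyl}-2-diazoacetate F4. Insertion with the matched enantiomer of Rh2(DOSP)4 (dirhodium tetrakis[N-(4-dodecylbenzenesulfonyl)prolinate]) in CH2Cl2 should then give, by double stereodifferentiation, (S)-1-oxo-1-(pyrrolidin-1-yl)propan-2-yl (2S,3S)-5-bromo-2-(3,4-dimethoxyphenyl)-7-methoxy-2,3-dihydro-1-benzofuran-3-carboxylate F5. The sense of the auxiliary for 2S,3S is assumed from the closest analogy with 7-methoxy-2-(3,4-dimethoxyphenyl) substrates. LiBH4 in THF cleaves the ester to alcohol 9 and returns the auxiliary.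

Step 3. Palladation of the diazo carbon may be slow at the hindered, electron-rich ortho-alkoxy aryl iodide, so that decomposition of ethyl diazoacetate at palladium or attack at the C–Br bond competes. The fallback separates C–C bond formation from introduction of the diazo group. It sets out from 4 and returns at 6. Palladium-catalysed coupling of 4 with the Reformatsky reagent BrZnCH2CO2Et (Pd(dba)2, Q-Phos, THF, rt; C–I should react before C–Br) gives ethyl 2-{5-bromo-2-[(3,4-dimethoxyphenyl)methoxy]-3-methoxyphenyl}acetate F6. Regitz diazo transfer (4-acetamidobenzenesulfonyl azide, DBU, MeCN) then gives 6.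

Step 13. Facial selectivity may be poor if the zinc chelate is not fully formed, in which case non-chelated Felkin–Anh delivery would give the syn diol. The fallback reduces before desilylation under catalyst control. It sets out from 16 and returns at 18, bypassing 17. Noyori transfer hydrogenation of 16 with RuCl(p-cymene)[(R,R)-TsDPEN] in HCO2H/Et3N gives (1S,2R)-2-[(tert-butyldimethylsilyl)oxy]-1-[(2S,3S)-2-(3,4-dimethoxyphenyl)-7-methoxy-3-methyl-2,3-dihydro-1-benzofuran-5-yl]propan-1-ol F7. On the usual aryl-ketone model this catalyst should deliver hydride to the face that gives 1S. TBAF/AcOH in THF then gives 18.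

**Further compounds**

F1 | step 4 | (S)-2-hydroxy-1-(pyrrolidin-1-yl)propan-1-one | C[C@H](O)C(=O)N1CCCC1
F2 | step 4 | (S)-1-oxo-1-(pyrrolidin-1-yl)propan-2-yl 2-bromoacetate | C[C@H](OC(=O)CBr)C(=O)N1CCCC1
F3 | step 4 | (S)-1-oxo-1-(pyrrolidin-1-yl)propan-2-yl 2-diazoacetate | C[C@H](OC(=O)C=[N+]=[N-])C(=O)N1CCCC1
F4 | step 4 | (S)-1-oxo-1-(pyrrolidin-1-yl)propan-2-yl 2-{5-bromo-2-[(3,4-dimethoxyphenyl)methoxy]-3-methoxyphenyl}-2-diazoacetate | C[C@H](OC(=O)C(=[N+]=[N-])c1cc(Br)cc(OC)c1OCc1ccc(OC)c(OC)c1)C(=O)N1CCCC1
F5 | step 4 | (S)-1-oxo-1-(pyrrolidin-1-yl)propan-2-yl (2S,3S)-5-bromo-2-(3,4-dimethoxyphenyl)-7-methoxy-2,3-dihydro-1-benzofuran-3-carboxylate | COc1ccc([C@H]2Oc3c(OC)cc(Br)cc3[C@@H]2C(=O)O[C@@H](C)C(=O)N4CCCC4)cc1OC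
F6 | step 3 | ethyl 2-{5-bromo-2-[(3,4-dimethoxyphenyl)methoxy]-3-methoxyphenyl}acetate | CCOC(=O)Cc1cc(Br)cc(OC)c1OCc1ccc(OC)c(OC)c1
F7 | step 13 | (1S,2R)-2-[(tert-butyldimethylsilyl)oxy]-1-[(2S,3S)-2-(3,4-dimethoxyphenyl)-7-methoxy-3-methyl-2,3-dihydro-1-benzofuran-5-yl]propan-1-ol | COc1ccc([C@H]2Oc3c(OC)cc([C@H](O)[C@@H](C)O[Si](C)(C)C(C)(C)C)cc3[C@@H]2C)cc1OC
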